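The route rests on cutting the cyclopentane ring C1–C2–C3–C5–C9 of the bicyclo[3.2.1]octane (C1 = isobutyryl-bearing bridgehead, C5 = prenylated bridgehead, C9 = one-carbon bridge, C2/C3 = two-carbon bridge) at C9–C5 and C2–C3. That ring carries both ring carbonyls (C9, C2) on the quaternary carbon C1 and an α-oxy acyl unit on its C5–C3 edge, which the key step reads as a 2,2-disubstituted malondialdehyde facing a captodative alkene. A SmI2 ketyl–olefin cyclisation/aldol cascade closes the cyclohexane and the cyclopentane in one operation and sets C1, C3 and C5 from the single C7 centre. Its precursor is an open chain in which C1 bears two formyl groups and the isobutyryl group and C5=C3 is an alkylidene dioxolanone.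

Key step: step 15

Atom labels used below (not IUPAC locants): C1 bridgehead with the isobutyryl group (carbonyl C11); C2 ring ketone; C3 carbinol carbon carrying the side-chain ketone C10; C5 prenylated bridgehead; C6 CH2; C7 prenylated CH; C8 CMe2; C9 bridging ketone.
Assumption: compounds 1, 21 and 22 are treated as catalogue chemicals.

Step 1
Reactants: 1 2,2-dimethyl-1,3-dioxane-5-carboxylic acid; 2 prenyl bromide
Product: 3 3-methylbut-2-en-1-yl 2,2-dimethyl-1,3-dioxane-5-carboxylate
Conditions: K2CO3, DMF, rt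
Reagents that add atoms: none
Why: O-alkylation of the carboxylate by the allylic bromide (SN2) should give the prenyl ester; no stereocentre is formed.

Step 2
Reactants: 3 3-methylbut-2-en-1-yl 2,2-dimethyl-1,3-dioxane-5-carboxylate
Product: 6 2,2-dimethyl-5-(2-methylbut-3-en-2-yl)-1,3-dioxane-5-carboxylic acid, via trimethylsilyl ketene acetal 4 (not isolated), via trimethylsilyl ester 5 (not isolated)
Conditions: LDA, TMSCl, THF, −78 °C → 60 °C; then aqueous work-up at pH 4
Reagents that add atoms: none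
Why: Ireland–Claisen rearrangement of the silyl ketene acetal should join the two quaternary carbons C1 and C8 by a [3,3] shift (reverse prenylation); neither new centre is stereogenic.

Step 3
Reactants: 6 2,2-dimethyl-5-(2-methylbut-3-en-2-yl)-1,3-dioxane-5-carboxylic acid; 7 isopropylmagnesium chloride
Product: 9 1-[2,2-dimethyl-5-(2-methylbut-3-en-2-yl)-1,3-dioxan-5-yl]-2-methylpropan-1-one, via acid chloride 8 (not isolated)
Conditions: 1-chloro-N,N,2-trimethylprop-1-en-1-amine, CH2Cl2, 0 °C → rt; then 7, CuI (10 mol %), THF, −40 °C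
Reagents that add atoms: none
Why: copper-catalysed acylation of the Grignard reagent by the acid chloride (made under neutral conditions so that the acetonide survives) should stop at the doubly neopentyl ketone C11.

Step 4
Reactants: 9 1-[2,2-dimethyl-5-(2-methylbut-3-en-2-yl)-1,3-dioxan-5-yl]-2-methylpropan-1-one
Product: 11 1-[5-(4-hydroxy-2-methylbutan-2-yl)-2,2-dimethyl-1,3-dioxan-5-yl]-2-methylpropan-1-one, via B-alkyl-9-BBN adduct 10 (not isolated)
Conditions: 9-BBN, THF, 60 °C; then NaOH, H2O2, 0 °C → rt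
Reagents that add atoms: hydrogen peroxide, OO
Why: anti-Markovnikov hydroboration–oxidation of the monosubstituted alkene should give the primary alcohol at C6; 9-BBN should leave the hindered ketone alone.

Step 5
Reactants: 11 1-[5-(4-hydroxy-2-methylbutan-2-yl)-2,2-dimethyl-1,3-dioxan-5-yl]-2-methylpropan-1-one
Product: 13 3-[2,2-dimethyl-5-(2-methylpropanoyl)-1,3-dioxan-5-yl]-3-methylbutanoic acid, via aldehyde 12 (not isolated)
Conditions: TEMPO (cat.), PhI(OAc)2, MeCN/pH 7 buffer, rt
Reagents that add atoms: water, O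
Why: TEMPO/PhI(OAc)2 oxidation of the primary alcohol through the aldehyde hydrate should give the acid under buffered conditions that spare the acetonide.

Step 6
Reactants: 13 3-[2,2-dimethyl-5-(2-methylpropanoyl)-1,3-dioxan-5-yl]-3-methylbutanoic acid; 14 (S)-4-benzyloxazolidin-2-one
Product: 16 (4S)-4-benzyl-3-{3-[2,2-dimethyl-5-(2-methylpropanoyl)-1,3-dioxan-5-yl]-3-methylbutanoyl}oxazolidin-2-one, via mixed pivalic anhydride 15 (not isolated)
Conditions: PivCl, Et3N, THF, −20 °C; then 14, LiCl, rt
Reagents that add atoms: none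
Why: N-acylation of the oxazolidinone through the mixed anhydride should occur at the less hindered CH2-acyl carbonyl.

Step 7
Reactants: 16 (4S)-4-benzyl-3-{3-[2,2-dimethyl-5-(2-methylpropanoyl)-1,3-dioxan-5-yl]-3-methylbutanoyl}oxazolidin-2-one; 2 prenyl bromide
Product: 18 (4S)-4-benzyl-3-{(2S)-2-{2-[2,2-dimethyl-5-(2-methylpropanoyl)-1,3-dioxan-5-yl]propan-2-yl}-5-methylhex-4-enoyl}oxazolidin-2-one, via sodium Z-enolate 17 (not isolated)
Conditions: NaHMDS, THF, −78 °C; then 2, −78 → −30 °C
Reagents that add atoms: none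
Why: Evans alkylation, in which the chelated Z-enolate is attacked by prenyl bromide on the face opposite the benzyl group, should set C7 as (S) here, which is the arrangement that becomes (R)-C7 of the target.

Step 8
Reactants: 18 (4S)-4-benzyl-3-{(2S)-2-{2-[2,2-dimethyl-5-(2-methylpropanoyl)-1,3-dioxan-5-yl]propan-2-yl}-5-methylhex-4-enoyl}oxazolidin-2-one
Product: 19 1-{5-[(3S)-3-(hydroxymethyl)-2,6-dimethylhept-5-en-2-yl]-2,2-dimethyl-1,3-dioxan-5-yl}-2-methylpropan-1-one
Conditions: LiBH4, MeOH (1 equiv), Et2O, 0 °C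
Reagents that add atoms: none
Why: reductive removal of the auxiliary should occur at the activated imide carbonyl much faster than reduction of the doubly neopentyl isobutyryl ketone, without epimerising C7.

Step 9
Reactants: 19 1-{5-[(3S)-3-(hydroxymethyl)-2,6-dimethylhept-5-en-2-yl]-2,2-dimethyl-1,3-dioxan-5-yl}-2-methylpropan-1-one
Product: 20 1-{5-[(3S)-3-(iodomethyl)-2,6-dimethylhept-5-en-2-yl]-2,2-dimethyl-1,3-dioxan-5-yl}-2-methylpropan-1-one
Conditions: I2, PPh3, imidazole, CH2Cl2, 0 °C → rt
Reagents that add atoms: iodine, II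
Why: Appel-type iodination of the primary alcohol (SN2 at C6) should leave the C7 centre untouched.

Step 10
Reactants: 21 2,2-dimethyl-1,3-dioxolan-4-one; 22 4-methylpent-3-enoic acid
Product: 25 2,2-dimethyl-5-(4-methylpent-3-enoyl)-1,3-dioxolan-4-one, via acyl imidazole 23 (not isolated), via lithium enolate 24 (not isolated)
Conditions: 22, CDI, THF, rt; separately 21, LiHMDS (2.2 equiv), THF, −78 °C; combined at −78 °C; AcOH quench
Reagents that add atoms: none
Why: crossed Claisen C-acylation of the glycolate-acetonide enolate by the acyl imidazole should give the β-keto lactone, which is held as its enolate by the second equivalent of base.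

Step 11
Reactants: 25 2,2-dimethyl-5-(4-methylpent-3-enoyl)-1,3-dioxolan-4-one
Product: 27 (1E)-1-(2,2-dimethyl-5-oxo-1,3-dioxolan-4-ylidene)-4-methylpent-3-en-1-yl trifluoromethanesulfonate, via sodium enolate 26 (not isolated)
Conditions: NaH, THF, 0 °C; then PhNTf2, 0 °C → rt
Reagents that add atoms: N-phenylbis(trifluoromethanesulfonimide), O=S(=O)(N(c1ccccc1)S(=O)(=O)C(F)(F)F)C(F)(F)F
Why: O-triflation of the chelated enolate should give the enol triflate with the triflate cis to the lactone carbonyl; this geometry is lost again in step 15.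

Step 12
Reactants: 20 1-{5-[(3S)-3-(iodomethyl)-2,6-dimethylhept-5-en-2-yl]-2,2-dimethyl-1,3-dioxan-5-yl}-2-methylpropan-1-one; 27 (1E)-1-(2,2-dimethyl-5-oxo-1,3-dioxolan-4-ylidene)-4-methylpent-3-en-1-yl trifluoromethanesulfonate
Product: 29 (E)-5-[(7R)-7-{2-[2,2-dimethyl-5-(2-methylpropanoyl)-1,3-dioxan-5-yl]propan-2-yl}-2,10-dimethylundeca-2,9-dien-5-ylidene]-2,2-dimethyl-1,3-dioxolan-4-one, via alkylzinc iodide 28 (not isolated)
Conditions: Zn dust, LiCl, THF, 40 °C; then 27, Pd(OAc)2 (3 mol %), SPhos (6 mol %), THF, rt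
Reagents that add atoms: none
Why: Negishi sp3–sp2 coupling of the primary alkylzinc (zinc insertion tolerates ketone and acetal) with the electron-poor enol triflate should form C6–C5 with retention of alkene geometry; C7 is untouched and is named (R) only through a change of CIP priorities.

Step 13
Reactants: 29 (E)-5-[(7R)-7-{2-[2,2-dimethyl-5-(2-methylpropanoyl)-1,3-dioxan-5-yl]propan-2-yl}-2,10-dimethylundeca-2,9-dien-5-ylidene]-2,2-dimethyl-1,3-dioxolan-4-one
Product: 30 (E)-5-{(7R)-7-[4-hydroxy-3-(hydroxymethyl)-2-methyl-3-(2-methylpropanoyl)butan-2-yl]-2,10-dimethylundeca-2,9-dien-5-ylidene}-2,2-dimethyl-1,3-dioxolan-4-one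
Conditions: AcOH/THF/H2O (3:1:1), 40 °C
Reagents that add atoms: none
Why: acid hydrolysis should cleave the dialkyl acetonide selectively, because the dioxolanone is a far less basic enol/acyl ketal.

Step 14
Reactants: 30 (E)-5-{(7R)-7-[4-hydroxy-3-(hydroxymethyl)-2-methyl-3-(2-methylpropanoyl)butan-2-yl]-2,10-dimethylundeca-2,9-dien-5-ylidene}-2,2-dimethyl-1,3-dioxolan-4-one
Product: 31 2-[(3R,5E)-5-(2,2-dimethyl-5-oxo-1,3-dioxolan-4-ylidene)-2,8-dimethyl-3-(3-methylbut-2-en-1-yl)non-7-en-2-yl]-2-(2-methylpropanoyl)propanedial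
Conditions: Dess–Martin periodinane, NaHCO3, CH2Cl2, 0 °C → rt; crude product used at once
Reagents that add atoms: none
Why: Dess–Martin oxidation of both neopentyl primary alcohols should give the non-enolisable dialdehyde under buffered, non-nucleophilic conditions that avoid deformylation.

Step 15
Reactants: 31 2-[(3R,5E)-5-(2,2-dimethyl-5-oxo-1,3-dioxolan-4-ylidene)-2,8-dimethyl-3-(3-methylbut-2-en-1-yl)non-7-en-2-yl]-2-(2-methylpropanoyl)propanedial
Product: 33 bicyclo[3.2.1]octane-2,9-diol with the dioxolanone spiro-fused at C3 (labels as above), via samarium(III) enolate 32 (not isolated)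
Conditions: SmI2 (2.5 equiv, 0.1 M in THF), THF, −78 °C; then sat. aq. NH4Cl at −78 °C
Reagents that add atoms: none
Why: Sm(II) should reduce one of the two equivalent formyl groups to a ketyl that adds 6-exo-trig to C5 of the captodative alkylidene dioxolanone (C9–C5), the resulting α-oxy-α-acyl radical is reduced to a Sm(III) enolate, and this closes the five-membered ring by a 5-exo aldol onto the remaining formyl group (C2–C3); the closest known reaction type is the SmI2 ketyl–olefin cyclisation/aldol cascade of dialdehydes onto unsaturated lactones. The cyclohexane should form through a chair transition state with the C7 prenyl group equatorial, the small formyl group (not the isobutyryl group) axial on C1 and the dioxolanone carbon C3 axial on C5, an arrangement held by Sm(III) chelation of the ketyl oxygen, the second formyl oxygen and the lactone carbonyl; this fixes C1 and C5 relative to the existing C7 centre, and only this cis-diaxial isomer can close the second ring. C3 is set in the chelated aldol, which places the samarium-bound enolate oxygen, and hence C10, on the open face syn to C9 and leaves the ring oxygen (the later C3–OH) endo. The C9 and C2 carbinol centres are expected as drawn (C9–OH over the new two-carbon bridge, C2–OH exo) but are erased in step 17. The step needs ketyl formation at a formyl group in preference to the hindered ketone, 6-exo addition faster than pinacol closure between the geminal formyl groups, and aldol faster than enolate protonation; the activated acceptor, the cis-diaxial proximity of enolate and aldehyde and aprotic conditions at −78 °C are relied on for this.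

Step 16
Reactants: 33 bicyclo[3.2.1]octane-2,9-diol with the dioxolanone spiro-fused at C3; 34 2-methylbut-3-yn-2-ol
Product: 37 bicyclo[3.2.1]octane-2,3,9-triol carrying the 4-hydroxy-4-methylpent-2-ynoyl group at C3 (labels as above), via dilithium alkynide 35 (not isolated), via hemiketal alkoxide 36 (not isolated)
Conditions: 34 (6 equiv), n-BuLi (12 equiv), THF, −78 → 0 °C; then 33, −78 → −40 °C; sat. aq. NH4Cl
Reagents that add atoms: none
Why: single addition of the lithium acetylide to the activated lactone carbonyl should give a hemiketal alkoxide that is stable in the cold and collapses on work-up with loss of acetone, unveiling the ynone C10 and the C3 hydroxyl without breaking any bond to C3.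

Step 17
Reactants: 37 bicyclo[3.2.1]octane-2,3,9-triol carrying the 4-hydroxy-4-methylpent-2-ynoyl group at C3
Product: 38 (1S,3R,5R,7S)-7-hydroxy-7-(4-hydroxy-4-methylpent-2-ynoyl)-4,4-dimethyl-1,3-bis(3-methylbut-2-en-1-yl)-5-(2-methylpropanoyl)bicyclo[3.2.1]octane-6,8-dione
Conditions: Dess–Martin periodinane, NaHCO3, CH2Cl2, 0 °C → rt
Reagents that add atoms: none
Why: Dess–Martin oxidation should convert the two secondary carbinols into the C9 and C2 ketones while the tertiary alcohols and the ynone stay inert.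

Step 18
Reactants: 38 (1S,3R,5R,7S)-7-hydroxy-7-(4-hydroxy-4-methylpent-2-ynoyl)-4,4-dimethyl-1,3-bis(3-methylbut-2-en-1-yl)-5-(2-methylpropanoyl)bicyclo[3.2.1]octane-6,8-dione
Product: 39 (1S,3R,5R,7S)-7-hydroxy-7-[(2Z)-4-hydroxy-4-methylpent-2-enoyl]-4,4-dimethyl-1,3-bis(3-methylbut-2-en-1-yl)-5-(2-methylpropanoyl)bicyclo[3.2.1]octane-6,8-dione (CNP0190794.1)
Conditions: H2 (1 atm), Lindlar catalyst, quinoline, EtOAc, 0 °C; stopped after one equivalent of H2
Reagents that add atoms: none
Why: Lindlar semi-hydrogenation (syn addition of one equivalent of hydrogen to the ynone) should give the (Z)-enone, the trisubstituted prenyl alkenes being inert to the poisoned catalyst.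

Compound list
1 | 2,2-dimethyl-1,3-dioxane-5-carboxylic acid | CC1(C)OCC(CO1)C(=O)O | starting material
2 | prenyl bromide (1-bromo-3-methylbut-2-ene) | CC(C)=CCBr | starting material
3 | 3-methylbut-2-en-1-yl 2,2-dimethyl-1,3-dioxane-5-carboxylate | CC(C)=CCOC(=O)C1COC(C)(C)OC1 | intermediate
4 | trimethylsilyl ketene acetal of 3 (not isolated) | CC(C)=CCOC(O[Si](C)(C)C)=C1COC(C)(C)OC1 | intermediate
5 | trimethylsilyl ester of 6 (not isolated) | C=CC(C)(C)C1(COC(C)(C)OC1)C(=O)O[Si](C)(C)C | intermediate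
6 | 2,2-dimethyl-5-(2-methylbut-3-en-2-yl)-1,3-dioxane-5-carboxylic acid | C=CC(C)(C)C1(COC(C)(C)OC1)C(=O)O | intermediate
7 | isopropylmagnesium chloride | CC(C)[Mg]Cl | starting material
8 | acid chloride of 6 (not isolated) | C=CC(C)(C)C1(COC(C)(C)OC1)C(Cl)=O | intermediate
9 | 1-[2,2-dimethyl-5-(2-methylbut-3-en-2-yl)-1,3-dioxan-5-yl]-2-methylpropan-1-one | C=CC(C)(C)C1(COC(C)(C)OC1)C(=O)C(C)C | intermediate
10 | B-alkyl-9-BBN adduct of 9 (not isolated) | CC(C)C(=O)C1(COC(C)(C)OC1)C(C)(C)CCB1C2CCCC1CCC2 | intermediate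
11 | 1-[5-(4-hydroxy-2-methylbutan-2-yl)-2,2-dimethyl-1,3-dioxan-5-yl]-2-methylpropan-1-one | CC(C)C(=O)C1(COC(C)(C)OC1)C(C)(C)CCO | intermediate
12 | 3-[2,2-dimethyl-5-(2-methylpropanoyl)-1,3-dioxan-5-yl]-3-methylbutanal (not isolated) | CC(C)C(=O)C1(COC(C)(C)OC1)C(C)(C)CC=O | intermediate
13 | 3-[2,2-dimethyl-5-(2-methylpropanoyl)-1,3-dioxan-5-yl]-3-methylbutanoic acid | CC(C)C(=O)C1(COC(C)(C)OC1)C(C)(C)CC(=O)O | intermediate
14 | (S)-4-benzyloxazolidin-2-one | O=C1N[C@@H](Cc2ccccc2)CO1 | starting material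
15 | mixed pivalic anhydride of 13 (not isolated) | CC(C)C(=O)C1(COC(C)(C)OC1)C(C)(C)CC(=O)OC(=O)C(C)(C)C | intermediate
16 | (4S)-4-benzyl-3-{3-[2,2-dimethyl-5-(2-methylpropanoyl)-1,3-dioxan-5-yl]-3-methylbutanoyl}oxazolidin-2-one | CC(C)C(=O)C1(COC(C)(C)OC1)C(C)(C)CC(=O)N1[C@@H](Cc2ccccc2)COC1=O | intermediate
17 | sodium (Z)-enolate of 16 (not isolated) | [Na+].CC(C)C(=O)C1(COC(C)(C)OC1)C(C)(C)/C=C(\[O-])N1[C@@H](Cc2ccccc2)COC1=O | intermediate
18 | (4S)-4-benzyl-3-{(2S)-2-{2-[2,2-dimethyl-5-(2-methylpropanoyl)-1,3-dioxan-5-yl]propan-2-yl}-5-methylhex-4-enoyl}oxazolidin-2-one | CC(C)C(=O)C1(COC(C)(C)OC1)C(C)(C)[C@H](CC=C(C)C)C(=O)N1[C@@H](Cc2ccccc2)COC1=O | intermediate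
19 | 1-{5-[(3S)-3-(hydroxymethyl)-2,6-dimethylhept-5-en-2-yl]-2,2-dimethyl-1,3-dioxan-5-yl}-2-methylpropan-1-one | CC(C)C(=O)C1(COC(C)(C)OC1)C(C)(C)[C@H](CC=C(C)C)CO | intermediate
20 | 1-{5-[(3S)-3-(iodomethyl)-2,6-dimethylhept-5-en-2-yl]-2,2-dimethyl-1,3-dioxan-5-yl}-2-methylpropan-1-one | CC(C)C(=O)C1(COC(C)(C)OC1)C(C)(C)[C@H](CC=C(C)C)CI | intermediate
21 | 2,2-dimethyl-1,3-dioxolan-4-one | CC1(C)OCC(=O)O1 | starting material
22 | 4-methylpent-3-enoic acid | CC(C)=CCC(=O)O | starting material
23 | 1-(4-methylpent-3-enoyl)imidazole (not isolated) | CC(C)=CCC(=O)n1ccnc1 | intermediate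
24 | lithium enolate of 21 (not isolated) | [Li+].CC1(C)OC=C([O-])O1 | intermediate
25 | 2,2-dimethyl-5-(4-methylpent-3-enoyl)-1,3-dioxolan-4-one (largely enolised) | CC(C)=CCC(=O)C1OC(C)(C)OC1=O | intermediate
26 | sodium enolate of 25 (not isolated) | [Na+].CC(C)=CC/C([O-])=C1\OC(C)(C)OC1=O | intermediate
27 | (1E)-1-(2,2-dimethyl-5-oxo-1,3-dioxolan-4-ylidene)-4-methylpent-3-en-1-yl trifluoromethanesulfonate | CC(C)=CC/C(OS(=O)(=O)C(F)(F)F)=C1\OC(C)(C)OC1=O | intermediate
28 | alkylzinc iodide from 20 (not isolated) | CC(C)C(=O)C1(COC(C)(C)OC1)C(C)(C)[C@H](CC=C(C)C)C[Zn]I | intermediate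
29 | (E)-5-[(7R)-7-{2-[2,2-dimethyl-5-(2-methylpropanoyl)-1,3-dioxan-5-yl]propan-2-yl}-2,10-dimethylundeca-2,9-dien-5-ylidene]-2,2-dimethyl-1,3-dioxolan-4-one | CC(C)C(=O)C1(COC(C)(C)OC1)C(C)(C)[C@H](CC=C(C)C)C/C(CC=C(C)C)=C2/OC(C)(C)OC2=O | intermediate
30 | (E)-5-{(7R)-7-[4-hydroxy-3-(hydroxymethyl)-2-methyl-3-(2-methylpropanoyl)butan-2-yl]-2,10-dimethylundeca-2,9-dien-5-ylidene}-2,2-dimethyl-1,3-dioxolan-4-one | CC(C)C(=O)C(CO)(CO)C(C)(C)[C@H](CC=C(C)C)C/C(CC=C(C)C)=C1/OC(C)(C)OC1=O | intermediate
31 | 2-[(3R,5E)-5-(2,2-dimethyl-5-oxo-1,3-dioxolan-4-ylidene)-2,8-dimethyl-3-(3-methylbut-2-en-1-yl)non-7-en-2-yl]-2-(2-methylpropanoyl)propanedial | CC(C)C(=O)C(C=O)(C=O)C(C)(C)[C@H](CC=C(C)C)C/C(CC=C(C)C)=C1/OC(C)(C)OC1=O | intermediate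
32 | samarium(III) alkoxide/enolate after closure of C9–C5: cyclohexane with C7 prenyl equatorial, C1 formyl axial and the C5 dioxolanone enolate axial (not isolated) | CC(C)=CC[C@@H]1C[C@@](CC=C(C)C)(C2=C(O[Sm](I)I)OC(C)(C)O2)[C@@H](O[Sm](I)I)[C@@](C(=O)C(C)C)(C=O)C1(C)C | intermediate
33 | bicyclo[3.2.1]octane-2,9-diol with 2,2-dimethyl-1,3-dioxolan-4-one spiro-fused at C3 (labels as above): C1 isobutyryl; C5 prenyl; C7 prenyl exo; C8 gem-dimethyl; lactone carbonyl exo and ring oxygen endo at C3; C9–OH over the C2–C3 bridge; C2–OH exo | CC(C)=CC[C@@H]1C[C@]2(CC=C(C)C)[C@@H](O)[C@@](C(=O)C(C)C)([C@@H](O)[C@@]2(OC(C)(C)O3)C3=O)C1(C)C | intermediate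
34 | 2-methylbut-3-yn-2-ol | CC(C)(O)C#C | starting material
35 | dilithium salt of 34 (alkoxide and acetylide; not isolated) | [Li+].[Li+].CC(C)([O-])C#[C-] | intermediate
36 | lithium hemiketal alkoxide formed by addition of 35 to the lactone carbonyl of 33 (not isolated) | CC(C)=CC[C@@H]1C[C@]2(CC=C(C)C)[C@@H]([O-])[C@@](C(=O)C(C)C)([C@@H]([O-])[C@@]2(OC(C)(C)O3)C3([O-])C#CC(C)(C)[O-])C1(C)C.[Li+].[Li+].[Li+].[Li+] | intermediate
37 | bicyclo[3.2.1]octane-2,3,9-triol with the 4-hydroxy-4-methylpent-2-ynoyl group exo at C3 (labels as above; other stereochemistry as in 33) | CC(C)=CC[C@@H]1C[C@]2(CC=C(C)C)[C@@H](O)[C@@](C(=O)C(C)C)([C@@H](O)[C@@]2(O)C(=O)C#CC(C)(C)O)C1(C)C | intermediate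
38 | (1S,3R,5R,7S)-7-hydroxy-7-(4-hydroxy-4-methylpent-2-ynoyl)-4,4-dimethyl-1,3-bis(3-methylbut-2-en-1-yl)-5-(2-methylpropanoyl)bicyclo[3.2.1]octane-6,8-dione | CC(C)=CC[C@@H]1C[C@]2(CC=C(C)C)C(=O)[C@@](C(=O)C(C)C)(C(=O)[C@@]2(O)C(=O)C#CC(C)(C)O)C1(C)C | intermediate
39 | (1S,3R,5R,7S)-7-hydroxy-7-[(2Z)-4-hydroxy-4-methylpent-2-enoyl]-4,4-dimethyl-1,3-bis(3-methylbut-2-en-1-yl)-5-(2-methylpropanoyl)bicyclo[3.2.1]octane-6,8-dione (CNP0190794.1) | CC(C)=CC[C@@H]1C[C@]2(CC=C(C)C)C(=O)[C@@](C(=O)C(C)C)(C(=O)[C@@]2(O)C(=O)/C=C\C(C)(C)O)C1(C)C | target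

Total step count: 18. Longest linear sequence: 16 steps (steps 1–9 and 12–18); steps 10 and 11 make the enol triflate 27 separately.

Steps most likely to fail

Step 15 (key step). The ketyl may be diverted into pinacol-type coupling between the two geminal formyl groups or into simple reduction. The radical may attack the wrong face of C5, so that the enolate cannot reach the second formyl group. The samarium enolate may be protonated before the aldol. The fallback replaces the radical cascade by polar umpolung and sets out from 31. A triazolium-derived N-heterocyclic carbene (DBU, toluene) should promote an intramolecular Stetter addition of one formyl group to C5, and the enolate so formed should close onto the second formyl group in an aldol reaction, giving keto alcohol F1. Reduction of the strained C9 ketone (NaBH4, MeOH, −40 °C) should give diol F2. F2 is carried through the acetylide addition of step 16 to ynone tetraol F3. Oxidation as in step 17 brings the sequence back to the route at 38.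

Step 16. Addition to the neopentyl spiro-lactone carbonyl may be slow, and on warming the C2 alkoxide may undergo retro-aldol cleavage or the acetylide may attack the C11 ketone. The fallback lowers the oxidation level of C10 first and sets out from 33. DIBAL-H (CH2Cl2, −78 °C) should reduce the dioxolanone to its lactol, which loses acetone on work-up to give α-hydroxy aldehyde F4. Any C11 carbinol formed here would be re-oxidised later. Addition of 35 to the aldehyde at −78 °C should give propargylic alcohol F5 as a mixture of C10 epimers. The oxidation of step 17, which now also converts the C10 carbinol into the ynone, returns the material to the route at 38.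

Step 12. β-Hydride elimination from the alkylpalladium intermediate, protonolysis of the alkylzinc or hydrolysis of the tetrasubstituted enol triflate may outrun the coupling. The fallback builds the alkene by carbonyl addition and elimination and sets out from 20, again through 28. Palladium-catalysed acylation of 28 with 4-methylpent-3-enoyl chloride F6 (from 22 and oxalyl chloride) should give ketone F7. Addition of the cerium enolate of 21 at −78 °C with acetylation of the aldolate in the same flask should give β-acetoxy lactone F8. E1cB elimination with DBU returns to the route at 29, obtained as an E/Z mixture; both isomers are usable because the alkene geometry is lost in step 15.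

Further compounds
F1 | step 15 | Stetter–aldol product: C9 ketone and C2 carbinol with the spiro-dioxolanone at C3 (C2 configuration unassigned) | CC(C)=CC[C@@H]1C[C@]2(CC=C(C)C)C(=O)[C@@](C(=O)C(C)C)(C(O)[C@@]2(OC(C)(C)O3)C3=O)C1(C)C
F2 | step 15 | C2,C9-diol from F1 (carbinol configurations unassigned) | CC(C)=CC[C@@H]1C[C@]2(CC=C(C)C)C(O)[C@@](C(=O)C(C)C)(C(O)[C@@]2(OC(C)(C)O3)C3=O)C1(C)C
F3 | step 15 | ynone tetraol from F2 (C2 and C9 carbinol configurations unassigned) | CC(C)=CC[C@@H]1C[C@]2(CC=C(C)C)C(O)[C@@](C(=O)C(C)C)(C(O)[C@@]2(O)C(=O)C#CC(C)(C)O)C1(C)C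
F4 | step 16 | α-hydroxy aldehyde: 2,3,9-triol with a formyl group exo at C3 | CC(C)=CC[C@@H]1C[C@]2(CC=C(C)C)[C@@H](O)[C@@](C(=O)C(C)C)([C@@H](O)[C@@]2(O)C=O)C1(C)C
F5 | step 16 | propargylic alcohol from F4 and 35 (C10 epimers) | CC(C)=CC[C@@H]1C[C@]2(CC=C(C)C)[C@@H](O)[C@@](C(=O)C(C)C)([C@@H](O)[C@@]2(O)C(O)C#CC(C)(C)O)C1(C)C
F6 | step 12 | 4-methylpent-3-enoyl chloride | CC(C)=CCC(Cl)=O
F7 | step 12 | 1-{5-[(3R)-2,8-dimethyl-3-(3-methylbut-2-en-1-yl)-5-oxonon-7-en-2-yl]-2,2-dimethyl-1,3-dioxan-5-yl}-2-methylpropan-1-one | CC(C)C(=O)C1(COC(C)(C)OC1)C(C)(C)[C@H](CC=C(C)C)CC(=O)CC=C(C)C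
F8 | step 12 | β-acetoxy lactone from F7 and the enolate of 21 (new centres unassigned) | CC(C)C(=O)C1(COC(C)(C)OC1)C(C)(C)[C@H](CC=C(C)C)CC(CC=C(C)C)(OC(C)=O)C2OC(C)(C)OC2=O
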